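With C1 the alkyne-bearing ring carbon, C2 the vinylic CH, C3 the acetate carbon, C4 the methyl ether carbon and C5/C6 the free carbinols, the route rests on cutting the C5–C6 bond. The feature exploited is the cis-5,6-diol of the cyclohexene ring, lying trans to the C4 methoxy group, which maps onto a reductive carbonyl–carbonyl (pinacol) ring closure. In one operation SmI2 should close the six-membered ring and set both carbinol centres from an open-chain (Z)-2-alkynylhex-2-enedial that already carries the C3 silyl ether, the C4 methyl ether and a silyl-capped alkyne. This dialdehyde is built from (R)-glycidol and a butadiyne; the dienol side chain is attached last by Sonogashira coupling.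

Key step: step 11

Remark on the chemistry: ring positions are cited in the target numbering above (target = 3S,4R,5S,6S). The CIP letter at some centres changes along the route with the substituents although no bond to them is broken; the SMILES strings are authoritative. PMB = 4-methoxybenzyl, TBS = tert-butyldimethylsilyl, TMS = trimethylsilyl.

Step 1
Reactants: 1 (R)-glycidol
Product: 2 (S)-2-{[(4-methoxybenzyl)oxy]methyl}oxirane
Conditions: NaH, PMBCl, Bu4NI (cat.), THF/DMF, 0 °C → rt
Reagents that add atoms: 4-methoxybenzyl chloride, COc1ccc(CCl)cc1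
Why: Williamson etherification of the primary alkoxide leaves the stereocentre untouched (a Payne rearrangement of glycidol is degenerate and returns the same enantiomer); the letter changes from R to S only through the CIP priorities.

Step 2
Reactants: 2 (S)-2-{[(4-methoxybenzyl)oxy]methyl}oxirane
Product: 3 (S)-1-[(4-methoxybenzyl)oxy]but-3-en-2-ol
Conditions: Me3S+ I−, n-BuLi, THF, −10 °C → rt
Reagents that add atoms: trimethylsulfonium iodide, C[S+](C)C.[I-]
Why: Dimethylsulfonium methylide opens the epoxide at its terminal carbon and further ylide induces loss of Me2S from the sulfonium betaine, a one-carbon epoxide-to-allylic-alcohol homologation (sulfur ylide chemistry) that does not touch the C–O stereocentre.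

Step 3
Reactants: 3 (S)-1-[(4-methoxybenzyl)oxy]but-3-en-2-ol
Product: 4 (S)-3-methoxy-4-[(4-methoxybenzyl)oxy]but-1-ene
Conditions: NaH, MeI, THF, 0 °C → rt
Reagents that add atoms: iodomethane, CI
Why: Williamson O-methylation of the secondary alkoxide installs the future C4 methyl ether; the PMB ether and the alkene are inert.

Step 4
Reactants: 4 (S)-3-methoxy-4-[(4-methoxybenzyl)oxy]but-1-ene
Product: 6 (R)-2-methoxy-3-[(4-methoxybenzyl)oxy]propanal, via ozonide 5 (not isolated)
Conditions: O3, CH2Cl2, −78 °C (Sudan Red 7B end point); then Me2S, −78 °C → rt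
Reagents that add atoms: ozone, [O-][O+]=O
Why: Ozonolysis (Criegee mechanism) with reductive work-up cleaves the terminal alkene, which should react before the anisyl ring when the ozone feed is stopped at the indicator end point; the α-methoxy aldehyde is used crude to avoid epimerization.

Step 5
Reactants: 6 (R)-2-methoxy-3-[(4-methoxybenzyl)oxy]propanal; 7 1,4-bis(trimethylsilyl)buta-1,3-diyne
Product: 9 (2R,3S)-2-methoxy-1-[(4-methoxybenzyl)oxy]-7-(trimethylsilyl)hepta-4,6-diyn-3-ol, via lithiated diyne 8 (not isolated)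
Conditions: 7, MeLi·LiBr, THF, −78 °C → rt; then 6, THF, −78 °C
Reagents that add atoms: none
Why: MeLi·LiBr removes one TMS group to give the lithium diynide, whose 1,2-addition to the α-alkoxy aldehyde in THF should follow the polar Felkin–Anh model (attack anti to the C–OMe bond) and set the C3 carbinol as 3S (2,3-anti); the minor syn epimer is removed by chromatography.

Step 6
Reactants: 9 (2R,3S)-2-methoxy-1-[(4-methoxybenzyl)oxy]-7-(trimethylsilyl)hepta-4,6-diyn-3-ol
Product: 11 (2R,3S,4Z)-5-iodo-2-methoxy-1-[(4-methoxybenzyl)oxy]-7-(trimethylsilyl)hept-4-en-6-yn-3-ol, via cyclic alkenylalanate 10 (not isolated)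
Conditions: NaAlH2(OCH2CH2OMe)2, THF, −20 → 0 °C; then I2, THF, −78 °C
Reagents that add atoms: iodine, II
Why: Hydroxyl-directed trans-hydroalumination of the propargylic alcohol delivers hydride to the proximal alkyne carbon and leaves a five-membered alkenylalanate whose C–Al bond is iodinated with retention, so iodine should end up cis to the carbinol carbon (Z) while the distal silyl alkyne, lacking a directing group, stays intact.

Step 7
Reactants: 11 (2R,3S,4Z)-5-iodo-2-methoxy-1-[(4-methoxybenzyl)oxy]-7-(trimethylsilyl)hept-4-en-6-yn-3-ol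
Product: 12 tert-butyl({(2R,3S,4Z)-5-iodo-2-methoxy-1-[(4-methoxybenzyl)oxy]-7-(trimethylsilyl)hept-4-en-6-yn-3-yl}oxy)dimethylsilane
Conditions: TBSOTf, 2,6-lutidine, CH2Cl2, −78 → 0 °C
Reagents that add atoms: tert-butyldimethylsilyl trifluoromethanesulfonate, CC(C)(C)[Si](C)(C)OS(=O)(=O)C(F)(F)F
Why: Silyl triflate silylation of the hindered allylic alcohol under a non-nucleophilic base; the bulky silyl ether is chosen as a poor leaving group for the later reductive step.

Step 8
Reactants: 12 tert-butyl({(2R,3S,4Z)-5-iodo-2-methoxy-1-[(4-methoxybenzyl)oxy]-7-(trimethylsilyl)hept-4-en-6-yn-3-yl}oxy)dimethylsilane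
Product: 14 (2Z,4S,5R)-4-[(tert-butyldimethylsilyl)oxy]-5-methoxy-6-[(4-methoxybenzyl)oxy]-2-[(trimethylsilyl)ethynyl]hex-2-enal, via alkenyllithium 13 (not isolated)
Conditions: t-BuLi (2.1 equiv), Et2O, −78 °C; then DMF, −78 °C; cold buffered aqueous quench
Reagents that add atoms: N,N-dimethylformamide, CN(C)C=O
Why: Iodine–lithium exchange should proceed with retention at −78 °C (the lithium cis to the chain can be held by the C4 methoxy oxygen) and formylation of the alkenyllithium with DMF (Bouveault-type) places the aldehyde cis to C3, giving the Z-enynal.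

Step 9
Reactants: 14 (2Z,4S,5R)-4-[(tert-butyldimethylsilyl)oxy]-5-methoxy-6-[(4-methoxybenzyl)oxy]-2-[(trimethylsilyl)ethynyl]hex-2-enal
Product: 15 (2Z,4S,5R)-4-[(tert-butyldimethylsilyl)oxy]-6-hydroxy-5-methoxy-2-[(trimethylsilyl)ethynyl]hex-2-enal
Conditions: DDQ, CH2Cl2/pH 7 buffer, 0 °C
Reagents that add atoms: none
Why: Oxidative PMB cleavage by DDQ (hydride abstraction at the electron-rich benzylic carbon, then hydrolysis) under buffered two-phase conditions spares the TBS ether, the enal and the silyl alkyne; the alcohol is carried on at once so that it cannot add to the enal.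

Step 10
Reactants: 15 (2Z,4S,5R)-4-[(tert-butyldimethylsilyl)oxy]-6-hydroxy-5-methoxy-2-[(trimethylsilyl)ethynyl]hex-2-enal
Product: 16 (2Z,4S,5S)-4-[(tert-butyldimethylsilyl)oxy]-5-methoxy-2-[(trimethylsilyl)ethynyl]hex-2-enedial
Conditions: Dess–Martin periodinane, NaHCO3, CH2Cl2, 0 °C → rt
Reagents that add atoms: none
Why: Buffered Dess–Martin oxidation of the primary alcohol should give the α-methoxy aldehyde without epimerization at C4 or isomerization of the alkene.

Step 11
Reactants: 16 (2Z,4S,5S)-4-[(tert-butyldimethylsilyl)oxy]-5-methoxy-2-[(trimethylsilyl)ethynyl]hex-2-enedial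
Product: 17 (1S,2S,5S,6R)-5-[(tert-butyldimethylsilyl)oxy]-6-methoxy-3-[(trimethylsilyl)ethynyl]cyclohex-3-ene-1,2-diol
Conditions: SmI2 (2.5 equiv), t-BuOH, THF, −78 °C, 16 added slowly to the reductant
Reagents that add atoms: none
Why: Proposed new method: single-electron transfer from divalent samarium to the more easily reduced conjugated C6 carbonyl should give a ketyl bound to trivalent samarium whose carbon attacks the samarium-coordinated C5 aldehyde, after which a second electron and t-BuOH deliver the diol; the closest known reaction is the SmI2 pinacol cyclization of alkoxy-substituted 1,6-dialdehydes to cis-cyclohexane-1,2-diols, which has not been run with an enynal partner. The six-membered ring closes in a 6-exo-trig mode onto the C5 carbonyl carbon, the Z alkene holding C6 and C5 within bonding distance. The cis relationship of C5 and C6 is set by the samarium ion that ties both oxygens together in the cyclic transition state, and the new C5–O bond is placed anti to the C4 methoxy group to avoid dipolar and steric repulsion with that α-alkoxy substituent, so C4 fixes the absolute sense (5S,6S in target numbering). The step needs bond formation at C6 of the delocalized ketyl and not at C2, which the four-membered alternative rules out, and it needs cyclization to outrun a second reduction that would expel the C3 silyloxy group; the bulky, poorly leaving TBS ether, the absence of strongly reducing additives and −78 °C are meant to secure this.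

Step 12
Reactants: 17 (1S,2S,5S,6R)-5-[(tert-butyldimethylsilyl)oxy]-6-methoxy-3-[(trimethylsilyl)ethynyl]cyclohex-3-ene-1,2-diol
Product: 18 tert-butyl({(3aS,4R,5S,7aS)-4-methoxy-2,2-dimethyl-7-[(trimethylsilyl)ethynyl]-3a,4,5,7a-tetrahydro-1,3-benzodioxol-5-yl}oxy)dimethylsilane
Conditions: Me2C(OMe)2, PPTS (cat.), CH2Cl2, rt
Reagents that add atoms: 2,2-dimethoxypropane, COC(C)(C)OC
Why: Acid-catalysed transacetalization ties the cis-5,6-diol into a cis-fused isopropylidene acetal; PPTS should leave both silyl groups in place.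

Step 13
Reactants: 18 tert-butyl({(3aS,4R,5S,7aS)-4-methoxy-2,2-dimethyl-7-[(trimethylsilyl)ethynyl]-3a,4,5,7a-tetrahydro-1,3-benzodioxol-5-yl}oxy)dimethylsilane
Product: 19 (3aS,4S,5S,7aS)-7-ethynyl-4-methoxy-2,2-dimethyl-3a,4,5,7a-tetrahydro-1,3-benzodioxol-5-ol
Conditions: Bu4NF, THF, 0 °C → rt
Reagents that add atoms: none
Why: Fluoride cleaves both the Si–O bond of the TBS ether and the Si–C(sp) bond of the TMS alkyne in one operation, while the acetonide is inert.

Step 14
Reactants: 19 (3aS,4S,5S,7aS)-7-ethynyl-4-methoxy-2,2-dimethyl-3a,4,5,7a-tetrahydro-1,3-benzodioxol-5-ol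
Product: 20 (3aS,4S,5S,7aS)-7-ethynyl-4-methoxy-2,2-dimethyl-3a,4,5,7a-tetrahydro-1,3-benzodioxol-5-yl acetate
Conditions: Ac2O, pyridine, DMAP (cat.), CH2Cl2, 0 °C → rt
Reagents that add atoms: acetic anhydride, CC(=O)OC(C)=O
Why: DMAP-catalysed acylation of the only free hydroxyl installs the C3 acetate; no bond to C3 is broken, so its configuration is retained.

Step 15
Reactants: 20 (3aS,4S,5S,7aS)-7-ethynyl-4-methoxy-2,2-dimethyl-3a,4,5,7a-tetrahydro-1,3-benzodioxol-5-yl acetate
Product: 21 (1S,4S,5S,6R)-3-ethynyl-4,5-dihydroxy-6-methoxycyclohex-2-en-1-yl acetate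
Conditions: AcOH/H2O (4:1), 40 °C
Reagents that add atoms: none
Why: Mild aqueous-acid hydrolysis of the isopropylidene acetal frees the diol; the acetate tolerates aqueous acetic acid and should not migrate because C4 bears a methyl ether and the C5 hydroxyl is trans to it across the ring.

Step 16
Reactants: 22 2-methylbut-3-yn-2-ol
Product: 23 (E)-2-methyl-4-(tributylstannyl)but-3-en-2-ol
Conditions: Bu3SnH, AIBN (cat.), neat, 80 °C
Reagents that add atoms: tributyltin hydride, CCCC[SnH](CCCC)CCCC
Why: Radical hydrostannation places tin on the terminal carbon, and reversible stannyl radical addition equilibrates the product to the E isomer.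

Step 17
Reactants: 23 (E)-2-methyl-4-(tributylstannyl)but-3-en-2-ol; 24 2,3-dibromopropene
Product: 25 (3E)-6-bromo-2-methylhepta-3,6-dien-2-ol
Conditions: Pd2(dba)3 (cat.), AsPh3, THF, 40 °C, excess 24
Reagents that add atoms: none
Why: Stille allyl–alkenyl coupling: zerovalent palladium inserts into the allylic C–Br bond far faster than into the vinylic one, the symmetrical 2-bromoallyl palladium intermediate makes regiochemistry moot, and the alkenyl group is transferred with retention of the E geometry.

Step 18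
Reactants: 21 (1S,4S,5S,6R)-3-ethynyl-4,5-dihydroxy-6-methoxycyclohex-2-en-1-yl acetate; 25 (3E)-6-bromo-2-methylhepta-3,6-dien-2-ol
Product: 26 (1S,4S,5S,6R)-4,5-dihydroxy-3-[(5E)-7-hydroxy-7-methyl-3-methylideneoct-5-en-1-yn-1-yl]-6-methoxycyclohex-2-en-1-yl acetate
Conditions: Pd(PPh3)4 (cat.), CuI (cat.), i-Pr2NH, THF, rt → 40 °C, degassed
Reagents that add atoms: none
Why: Sonogashira coupling of the terminal alkyne with the vinylic bromide forms the C(sp)–C(sp2) bond under a mild amine base that should leave the acetate, the diol and the tertiary allylic alcohol untouched; no stereocentre is involved.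

Compound list
1 | (R)-glycidol | OC[C@@H]1CO1 | starting material
2 | (S)-2-{[(4-methoxybenzyl)oxy]methyl}oxirane | COc1ccc(COC[C@@H]2CO2)cc1 | intermediate
3 | (S)-1-[(4-methoxybenzyl)oxy]but-3-en-2-ol | COc1ccc(COC[C@@H](O)C=C)cc1 | intermediate
4 | (S)-3-methoxy-4-[(4-methoxybenzyl)oxy]but-1-ene | COc1ccc(COC[C@@H](OC)C=C)cc1 | intermediate
5 | 3-{(1R)-1-methoxy-2-[(4-methoxybenzyl)oxy]ethyl}-1,2,4-trioxolane, the ozonide of 4, epimers at the ring carbon, not isolated | COc1ccc(COC[C@@H](OC)C2OCOO2)cc1 | intermediate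
6 | (R)-2-methoxy-3-[(4-methoxybenzyl)oxy]propanal | O=C[C@H](OC)COCc1ccc(OC)cc1 | intermediate
7 | 1,4-bis(trimethylsilyl)buta-1,3-diyne | C[Si](C)(C)C#CC#C[Si](C)(C)C | starting material
8 | [4-(trimethylsilyl)buta-1,3-diyn-1-yl]lithium, not isolated | [Li]C#CC#C[Si](C)(C)C | intermediate
9 | (2R,3S)-2-methoxy-1-[(4-methoxybenzyl)oxy]-7-(trimethylsilyl)hepta-4,6-diyn-3-ol | C[Si](C)(C)C#CC#C[C@H](O)[C@H](OC)COCc1ccc(OC)cc1 | intermediate
10 | sodium alkenylalanate of 9: five-membered 1,2-oxaaluminole ring joining O3 and C5 of the chain, two 2-methoxyethoxy ligands on aluminium, not isolated | [Na+].COCCO[Al-]1(OCCOC)O[C@H]([C@H](OC)COCc2ccc(OC)cc2)C=C1C#C[Si](C)(C)C | intermediate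
11 | (2R,3S,4Z)-5-iodo-2-methoxy-1-[(4-methoxybenzyl)oxy]-7-(trimethylsilyl)hept-4-en-6-yn-3-ol | C[Si](C)(C)C#C/C(I)=C/[C@H](O)[C@H](OC)COCc1ccc(OC)cc1 | intermediate
12 | tert-butyl({(2R,3S,4Z)-5-iodo-2-methoxy-1-[(4-methoxybenzyl)oxy]-7-(trimethylsilyl)hept-4-en-6-yn-3-yl}oxy)dimethylsilane | C[Si](C)(C)C#C/C(I)=C/[C@H](O[Si](C)(C)C(C)(C)C)[C@H](OC)COCc1ccc(OC)cc1 | intermediate
13 | alkenyllithium from 12 (lithium in place of iodine, geometry retained), not isolated | C[Si](C)(C)C#C/C([Li])=C/[C@H](O[Si](C)(C)C(C)(C)C)[C@H](OC)COCc1ccc(OC)cc1 | intermediate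
14 | (2Z,4S,5R)-4-[(tert-butyldimethylsilyl)oxy]-5-methoxy-6-[(4-methoxybenzyl)oxy]-2-[(trimethylsilyl)ethynyl]hex-2-enal | O=C/C(C#C[Si](C)(C)C)=C\[C@H](O[Si](C)(C)C(C)(C)C)[C@H](OC)COCc1ccc(OC)cc1 | intermediate
15 | (2Z,4S,5R)-4-[(tert-butyldimethylsilyl)oxy]-6-hydroxy-5-methoxy-2-[(trimethylsilyl)ethynyl]hex-2-enal | O=C/C(C#C[Si](C)(C)C)=C\[C@H](O[Si](C)(C)C(C)(C)C)[C@H](OC)CO | intermediate
16 | (2Z,4S,5S)-4-[(tert-butyldimethylsilyl)oxy]-5-methoxy-2-[(trimethylsilyl)ethynyl]hex-2-enedial | O=C/C(C#C[Si](C)(C)C)=C\[C@H](O[Si](C)(C)C(C)(C)C)[C@H](OC)C=O | intermediate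
17 | (1S,2S,5S,6R)-5-[(tert-butyldimethylsilyl)oxy]-6-methoxy-3-[(trimethylsilyl)ethynyl]cyclohex-3-ene-1,2-diol | C[Si](C)(C)C#CC1=C[C@H](O[Si](C)(C)C(C)(C)C)[C@H](OC)[C@@H](O)[C@H]1O | intermediate
18 | tert-butyl({(3aS,4R,5S,7aS)-4-methoxy-2,2-dimethyl-7-[(trimethylsilyl)ethynyl]-3a,4,5,7a-tetrahydro-1,3-benzodioxol-5-yl}oxy)dimethylsilane | C[Si](C)(C)C#CC1=C[C@H](O[Si](C)(C)C(C)(C)C)[C@H](OC)[C@H]2OC(C)(C)O[C@@H]12 | intermediate
19 | (3aS,4S,5S,7aS)-7-ethynyl-4-methoxy-2,2-dimethyl-3a,4,5,7a-tetrahydro-1,3-benzodioxol-5-ol | C#CC1=C[C@H](O)[C@H](OC)[C@H]2OC(C)(C)O[C@@H]12 | intermediate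
20 | (3aS,4S,5S,7aS)-7-ethynyl-4-methoxy-2,2-dimethyl-3a,4,5,7a-tetrahydro-1,3-benzodioxol-5-yl acetate | C#CC1=C[C@H](OC(C)=O)[C@H](OC)[C@H]2OC(C)(C)O[C@@H]12 | intermediate
21 | (1S,4S,5S,6R)-3-ethynyl-4,5-dihydroxy-6-methoxycyclohex-2-en-1-yl acetate | C#CC1=C[C@H](OC(C)=O)[C@H](OC)[C@@H](O)[C@H]1O | intermediate
22 | 2-methylbut-3-yn-2-ol | CC(C)(O)C#C | starting material
23 | (E)-2-methyl-4-(tributylstannyl)but-3-en-2-ol | CCCC[Sn](CCCC)(CCCC)/C=C/C(C)(C)O | intermediate
24 | 2,3-dibromopropene | C=C(Br)CBr | starting material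
25 | (3E)-6-bromo-2-methylhepta-3,6-dien-2-ol | C=C(Br)C/C=C/C(C)(C)O | intermediate
26 | (1S,4S,5S,6R)-4,5-dihydroxy-3-[(5E)-7-hydroxy-7-methyl-3-methylideneoct-5-en-1-yn-1-yl]-6-methoxycyclohex-2-en-1-yl acetate (CNP0546270.2) | C=C(C#CC1=C[C@H](OC(C)=O)[C@H](OC)[C@@H](O)[C@H]1O)C/C=C/C(C)(C)O | target

Total step count: 18
Longest linear sequence: 16 (steps 1–15 and 18)

Steps most likely to fail

Step 11. The ketyl may take up a second electron before it cyclizes and expel the C3 silyloxy group, it may couple intermolecularly, or a poorly organized transition state may give the trans-diol. The fallback closes the ring by olefin metathesis and adds the diol afterwards, using known reaction types only; it sets out from dialdehyde 16 and comes back at diol 17. Double Wittig methylenation of 16 (Ph3PCH3Br, KN(SiMe3)2, THF, −78 °C) would give the triene tert-butyl({(3E,5S,6R)-6-methoxy-3-[(trimethylsilyl)ethynyl]octa-1,3,7-trien-5-yl}oxy)dimethylsilane F1. Ring-closing metathesis of the two vinyl groups (second-generation Hoveyda–Grubbs catalyst, CH2Cl2, 40 °C) would give the cyclohexa-1,3-diene tert-butyl({(1S,6R)-6-methoxy-3-[(trimethylsilyl)ethynyl]cyclohexa-2,4-dien-1-yl}oxy)dimethylsilane F2. Dihydroxylation (OsO4 cat., N-methylmorpholine N-oxide, acetone/H2O, 0 °C) should then attack the more electron-rich disubstituted C5=C6 alkene from the face opposite the C4 methoxy and C3 silyloxy groups, as in osmylations of protected cyclohexadiene cis-diols, and return 17.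

Step 5. Facial selectivity in the acetylide addition may be poor, since the small methoxy group gives only a modest Felkin–Anh bias and lithium chelation by the α- and β-oxygens favours the syn carbinol. The fallback replaces substrate control by catalyst control; it sets out from 9 obtained as a mixture of C3 epimers and comes back at diastereomerically pure 9. Oxidation of the mixture (Dess–Martin periodinane, CH2Cl2) would give the ynone (2R)-2-methoxy-1-[(4-methoxybenzyl)oxy]-7-(trimethylsilyl)hepta-4,6-diyn-3-one F3. Noyori asymmetric transfer hydrogenation (RuCl[(R,R)-TsDPEN](p-cymene), i-PrOH, rt) should then deliver the 3S carbinol, the alkynyl group taking the place the aryl group occupies in aryl ketone reductions.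

Step 8. The α-alkynyl alkenyllithium may lose its geometry through a linear cumulenyl form, or may react with DMF at the alkyne terminus. The fallback introduces the formyl carbon by palladium-catalysed carbonylation instead of an organolithium; it sets out from iodide 12 and comes back at enynal 14. Alkoxycarbonylation of 12 (PdCl2(PPh3)2 cat., CO (1 atm), MeOH, Et3N, DMF, 50 °C) would give, with retention of geometry, methyl (2Z,4S,5R)-4-[(tert-butyldimethylsilyl)oxy]-5-methoxy-6-[(4-methoxybenzyl)oxy]-2-[(trimethylsilyl)ethynyl]hex-2-enoate F4. Reduction with i-Bu2AlH (CH2Cl2, −78 °C) would give (2Z,4S,5R)-4-[(tert-butyldimethylsilyl)oxy]-5-methoxy-6-[(4-methoxybenzyl)oxy]-2-[(trimethylsilyl)ethynyl]hex-2-en-1-ol F5, and MnO2 (CH2Cl2, rt) would oxidize this allylic alcohol to 14.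

Further compounds
F1 | step 11 | tert-butyl({(3E,5S,6R)-6-methoxy-3-[(trimethylsilyl)ethynyl]octa-1,3,7-trien-5-yl}oxy)dimethylsilane | C=C/C(C#C[Si](C)(C)C)=C\[C@H](O[Si](C)(C)C(C)(C)C)[C@H](OC)C=C
F2 | step 11 | tert-butyl({(1S,6R)-6-methoxy-3-[(trimethylsilyl)ethynyl]cyclohexa-2,4-dien-1-yl}oxy)dimethylsilane | C[Si](C)(C)C#CC1=C[C@H](O[Si](C)(C)C(C)(C)C)[C@H](OC)C=C1
F3 | step 5 | (2R)-2-methoxy-1-[(4-methoxybenzyl)oxy]-7-(trimethylsilyl)hepta-4,6-diyn-3-one | C[Si](C)(C)C#CC#CC(=O)[C@H](OC)COCc1ccc(OC)cc1
F4 | step 8 | methyl (2Z,4S,5R)-4-[(tert-butyldimethylsilyl)oxy]-5-methoxy-6-[(4-methoxybenzyl)oxy]-2-[(trimethylsilyl)ethynyl]hex-2-enoate | COC(=O)/C(C#C[Si](C)(C)C)=C\[C@H](O[Si](C)(C)C(C)(C)C)[C@H](OC)COCc1ccc(OC)cc1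
F5 | step 8 | (2Z,4S,5R)-4-[(tert-butyldimethylsilyl)oxy]-5-methoxy-6-[(4-methoxybenzyl)oxy]-2-[(trimethylsilyl)ethynyl]hex-2-en-1-ol | OC/C(C#C[Si](C)(C)C)=C\[C@H](O[Si](C)(C)C(C)(C)C)[C@H](OC)COCc1ccc(OC)cc1
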